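The route rests on disconnecting the benzene ring of the phthalide (C3a, C4, C5, C6, C7, C7a) at C7–C7a and C4–C3a. The 5,7-dimethoxy pattern, the carboxyl carbon C1 on C7a and the carbinol carbon C3 on C3a are exactly what 1,3-dimethoxycyclohexa-1,3-diene leaves on a 4-oxygenated alk-2-ynoate. One thermal Alder–Rickert operation (Diels–Alder, then loss of ethene) builds the fully substituted arene regiospecifically without touching any stereocentre. Its precursor is the methyl (R)-4-silyloxydec-2-ynoate that already carries the six-carbon tether and the (2S,5R,7S)-spiroketal, made from two enantiopure epoxides, a hydrazone linchpin, hydroformylation and a catalytic asymmetric propiolate addition.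

Key step: step 7

Remarks on the chemistry
- Numbering: phthalide C1 (C=O), O2, C3, C3a, C4–C7, C7a; spiroketal O1, C2 (tether), C5 (spiro), O6, C7 (methyl). The target is (3R) at the phthalide and (2S,5R,7S) at the spiroketal, the E,E isomer in which each alkyl group is anti to the oxygen of the other ring.
- The C–O stereocentre C2 of the spiroketal cannot be equilibrated, so 1,2-epoxyoct-7-ene must enter as the single (S)-enantiomer; it is resolved in step 1.
- Assumption: the (S,S)-ProPhenol/Me2Zn catalyst is taken to deliver the alkynyl group to the Si face of an unbranched aldehyde, giving the (4R)-carbinol. The sense is to be checked by Mosher ester analysis on the first batch, and the (R,R)-ligand is used if the reverse is found.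

Step 1
Reactants: 1 racemic 1,2-epoxyoct-7-ene
Product: 2 (S)-1,2-epoxyoct-7-ene
Conditions: (S,S)-(salen)Co(III)OAc (0.5 mol%), H2O (0.55 equiv), neat, 0 °C to rt; vacuum distillation from the diol
Reagents that add atoms: none
Why: Jacobsen hydrolytic kinetic resolution, in which the (S,S)-catalyst should hydrolyse the (R)-epoxide selectively and leave the (S)-epoxide that supplies the non-epimerisable spiroketal C2 centre.

Step 2
Reactants: 2 (S)-1,2-epoxyoct-7-ene; 3 acetone N,N-dimethylhydrazone; 4 (S)-propylene oxide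
Product: 8 (2S,5R,7S)-2-(hex-5-en-1-yl)-7-methyl-1,6-dioxaspiro[4.4]nonane, via (5S)-2-(2,2-dimethylhydrazinylidene)undec-10-en-5-ol 5 (not isolated), via (2S,8S)-5-(2,2-dimethylhydrazinylidene)tetradec-13-ene-2,8-diol 6 (not isolated), via (2S,8S)-2,8-dihydroxytetradec-13-en-5-one 7 (not isolated)
Conditions: 3 (1.1 equiv), n-BuLi (1.1 equiv), THF, −78 to 0 °C; 2, 0 °C to rt; n-BuLi (1.2 equiv), −78 to 0 °C; 4 (1.5 equiv), 0 °C to rt; then 2 M aq HCl, rt; chromatography on Et3N-deactivated SiO2; the (5S) epimer re-equilibrated (PPTS, CH2Cl2) and recycled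
Reagents that add atoms: none
Why: Two successive Corey–Enders aza-enolate alkylations (α, then α′ at the remaining methyl, the less substituted site) open each epoxide at its CH2 terminus so both carbinol centres pass unchanged from 2 and 4, and aqueous acid then hydrolyses the hydrazone and closes the γ,γ′-dihydroxy ketone to the spiroketal by two 5-exo-trig additions, the acid-labile spiro centre C5 being set by equilibration, isolation of the (5R) epimer and recycling of the (5S) epimer.

Step 3
Reactants: 8 (2S,5R,7S)-2-(hex-5-en-1-yl)-7-methyl-1,6-dioxaspiro[4.4]nonane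
Product: 9 7-[(2S,5R,7S)-7-methyl-1,6-dioxaspiro[4.4]nonan-2-yl]heptanal
Conditions: Rh(acac)(CO)2 (0.5 mol%), Xantphos (2 mol%), CO/H2 (1:1, 10 bar), toluene, 80 °C
Reagents that add atoms: carbon monoxide, [C-]#[O+]
Why: Linear-selective Rh-catalysed hydroformylation, in which the wide-bite-angle diphosphine should enforce anti-Markovnikov hydrometalation of the terminal alkene before CO insertion, under neutral conditions that leave the spiroketal untouched.

Step 4
Reactants: 9 7-[(2S,5R,7S)-7-methyl-1,6-dioxaspiro[4.4]nonan-2-yl]heptanal; 10 methyl propiolate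
Product: 11 methyl (4R)-4-hydroxy-10-[(2S,5R,7S)-7-methyl-1,6-dioxaspiro[4.4]nonan-2-yl]dec-2-ynoate
Conditions: (S,S)-ProPhenol (10 mol%), Ph3PO (20 mol%), Me2Zn (3 equiv), 10 (3 equiv), toluene, 0–4 °C, slow addition of 9; aq NH4Cl
Reagents that add atoms: none
Why: Zn–ProPhenol catalytic asymmetric alkynylation, in which the dinuclear zinc complex binds the alkynylzinc and the aldehyde and should deliver the alkynyl group to the Si face to set the (4R) centre under catalyst control, the existing stereocentres being at least seven atoms away.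

Step 5
Reactants: 11 methyl (4R)-4-hydroxy-10-[(2S,5R,7S)-7-methyl-1,6-dioxaspiro[4.4]nonan-2-yl]dec-2-ynoate
Product: 12 methyl (4R)-4-[(tert-butyldimethylsilyl)oxy]-10-[(2S,5R,7S)-7-methyl-1,6-dioxaspiro[4.4]nonan-2-yl]dec-2-ynoate
Conditions: TBSCl (1.3 equiv), imidazole (2.5 equiv), DMF, 0 °C to rt
Reagents that add atoms: tert-butyldimethylsilyl chloride, CC(C)(C)[Si](C)(C)Cl
Why: Imidazole-promoted silylation of a secondary propargylic alcohol, mildly basic so that neither the spiro centre nor C4 is touched.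

Step 6
Reactants: 13 1,5-dimethoxycyclohexa-1,4-diene
Product: 14 1,3-dimethoxycyclohexa-1,3-diene
Conditions: RhCl(PPh3)3 (1 mol%), CHCl3 (filtered through basic alumina), reflux; distillation
Reagents that add atoms: none
Why: Rh(I)-catalysed double-bond migration should move one enol ether double bond into conjugation with the other, the conjugated diene being the more stable isomer and residual 13 being inert in step 7.

Step 7
Reactants: 12 methyl (4R)-4-[(tert-butyldimethylsilyl)oxy]-10-[(2S,5R,7S)-7-methyl-1,6-dioxaspiro[4.4]nonan-2-yl]dec-2-ynoate; 14 1,3-dimethoxycyclohexa-1,3-diene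
Product: 16 methyl 2-[(1R)-1-[(tert-butyldimethylsilyl)oxy]-7-[(2S,5R,7S)-7-methyl-1,6-dioxaspiro[4.4]nonan-2-yl]heptyl]-4,6-dimethoxybenzoate, via methyl 1,5-dimethoxy-3-[(1R)-1-[(tert-butyldimethylsilyl)oxy]-7-[(2S,5R,7S)-7-methyl-1,6-dioxaspiro[4.4]nonan-2-yl]heptyl]bicyclo[2.2.2]octa-2,5-diene-2-carboxylate 15 (not isolated)
Conditions: 14 (5 equiv), PhNMe2 (0.5 equiv), neat, sealed tube, Ar, 180 °C
Reagents that add atoms: none
Why: The electron-rich diene 14 and the ester-polarised alkyne of 12 should combine in a concerted, asynchronous normal-demand [4+2] in which the unsubstituted diene terminus C4 (largest HOMO coefficient, pushed by both methoxy groups) bonds to the ynoate β-carbon and the methoxy-bearing terminus C1 to the α-carbon, giving bicyclo[2.2.2]octadiene 15, which at the same temperature loses its ethano bridge as ethene by retro-[4+2], driven by aromatisation. This is the Alder–Rickert reaction, known for this diene with alk-2-ynoates as a route to 2,4-dimethoxy-6-alkylbenzoates. The benzene ring is closed by an intermolecular [4+2] cycloaddition that forms C7–C7a and C4–C3a, and the cycloreversion then reveals it. No stereocentre is created: the two bridgehead centres of 15 are transient, and the silyloxy centre and the spiroketal should pass unchanged through neutral thermal conditions buffered by the aniline. The only selectivity needed is regiochemistry, secured by the matched polarity of the 1,3-dioxygenated diene and the ynoate, while the silyl ether prevents premature lactonisation and isomerisation of the propargylic alcohol.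

Step 8
Reactants: 16 methyl 2-[(1R)-1-[(tert-butyldimethylsilyl)oxy]-7-[(2S,5R,7S)-7-methyl-1,6-dioxaspiro[4.4]nonan-2-yl]heptyl]-4,6-dimethoxybenzoate
Product: 17 (3R)-5,7-dimethoxy-3-{6-[(2S,5R,7S)-7-methyl-1,6-dioxaspiro[4.4]nonan-2-yl]hexyl}-2-benzofuran-1(3H)-one (target)
Conditions: TBAF (1.5 equiv), THF, 0 °C to rt; aq NH4Cl
Reagents that add atoms: none
Why: Fluoride desilylation should give the benzylic alkoxide, which attacks the ortho ester carbon in a 5-exo-trig lactonisation with loss of methoxide, the C3–O bond never being broken so that the (R) configuration is retained.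

Compound list
1 | racemic 1,2-epoxyoct-7-ene [2-(hex-5-en-1-yl)oxirane] | C=CCCCCC1CO1 | starting material
2 | (S)-1,2-epoxyoct-7-ene | C=CCCCC[C@H]1CO1 | intermediate
3 | acetone N,N-dimethylhydrazone | CC(C)=NN(C)C | starting material
4 | (S)-propylene oxide | C[C@H]1CO1 | starting material
5 | (5S)-2-(2,2-dimethylhydrazinylidene)undec-10-en-5-ol (lithium alkoxide in the flask; C=N geometry not defined) | C=CCCCC[C@H](O)CCC(C)=NN(C)C | intermediate
6 | (2S,8S)-5-(2,2-dimethylhydrazinylidene)tetradec-13-ene-2,8-diol | C[C@H](O)CCC(=NN(C)C)CC[C@@H](O)CCCCC=C | intermediate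
7 | (2S,8S)-2,8-dihydroxytetradec-13-en-5-one | C[C@H](O)CCC(=O)CC[C@@H](O)CCCCC=C | intermediate
8 | (2S,5R,7S)-2-(hex-5-en-1-yl)-7-methyl-1,6-dioxaspiro[4.4]nonane | C=CCCCC[C@H]1CC[C@@]2(CC[C@H](C)O2)O1 | intermediate
9 | 7-[(2S,5R,7S)-7-methyl-1,6-dioxaspiro[4.4]nonan-2-yl]heptanal | O=CCCCCCC[C@H]1CC[C@@]2(CC[C@H](C)O2)O1 | intermediate
10 | methyl propiolate | C#CC(=O)OC | starting material
11 | methyl (4R)-4-hydroxy-10-[(2S,5R,7S)-7-methyl-1,6-dioxaspiro[4.4]nonan-2-yl]dec-2-ynoate | COC(=O)C#C[C@H](O)CCCCCC[C@H]1CC[C@@]2(CC[C@H](C)O2)O1 | intermediate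
12 | methyl (4R)-4-[(tert-butyldimethylsilyl)oxy]-10-[(2S,5R,7S)-7-methyl-1,6-dioxaspiro[4.4]nonan-2-yl]dec-2-ynoate | COC(=O)C#C[C@@H](CCCCCC[C@H]1CC[C@@]2(CC[C@H](C)O2)O1)O[Si](C)(C)C(C)(C)C | intermediate
13 | 1,5-dimethoxycyclohexa-1,4-diene | COC1=CCC=C(OC)C1 | starting material
14 | 1,3-dimethoxycyclohexa-1,3-diene | COC1=CC(OC)=CCC1 | intermediate
15 | methyl 1,5-dimethoxy-3-[(1R)-1-[(tert-butyldimethylsilyl)oxy]-7-[(2S,5R,7S)-7-methyl-1,6-dioxaspiro[4.4]nonan-2-yl]heptyl]bicyclo[2.2.2]octa-2,5-diene-2-carboxylate (both bridgehead diastereomers) | COC12CCC(C(OC)=C1)C([C@@H](CCCCCC[C@H]3CC[C@@]4(CC[C@H](C)O4)O3)O[Si](C)(C)C(C)(C)C)=C2C(=O)OC | intermediate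
16 | methyl 2-[(1R)-1-[(tert-butyldimethylsilyl)oxy]-7-[(2S,5R,7S)-7-methyl-1,6-dioxaspiro[4.4]nonan-2-yl]heptyl]-4,6-dimethoxybenzoate | COc1cc(OC)c(C(=O)OC)c(c1)[C@@H](CCCCCC[C@H]1CC[C@@]2(CC[C@H](C)O2)O1)O[Si](C)(C)C(C)(C)C | intermediate
17 | (3R)-5,7-dimethoxy-3-{6-[(2S,5R,7S)-7-methyl-1,6-dioxaspiro[4.4]nonan-2-yl]hexyl}-2-benzofuran-1(3H)-one | COc1cc(OC)c2c(c1)[C@@H](CCCCCC[C@H]1CC[C@@]3(CC[C@H](C)O3)O1)OC2=O | target

Total step count: 8. Longest linear sequence: 7 (steps 1, 2, 3, 4, 5, 7, 8; step 6 is a one-step side branch).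

Steps most likely to fail

Step 7. At the temperature a disubstituted ynoate needs, cycloaddition may be outpaced by decomposition or polymerisation of the electron-rich diene or by thermal degradation of the propargylic silyl ether; trace acid may also epimerise the spiro centre. The fallback abandons the benzannulation and starts from a preformed arene, setting out from aldehyde 9. Addition of 3,5-dimethoxyphenylmagnesium bromide (THF, 0 °C) should give 1-(3,5-dimethoxyphenyl)-7-[(2S,5R,7S)-7-methyl-1,6-dioxaspiro[4.4]nonan-2-yl]heptan-1-ol F1 as a mixture of carbinol epimers. Dess–Martin oxidation (NaHCO3, CH2Cl2) gives the aryl ketone 1-(3,5-dimethoxyphenyl)-7-[(2S,5R,7S)-7-methyl-1,6-dioxaspiro[4.4]nonan-2-yl]heptan-1-one F2. Corey–Bakshi–Shibata reduction with (S)-Me-CBS and BH3·SMe2 should give the (1R)-alcohol F3. NBS (MeCN, NaHCO3, 0 °C) should brominate the ring position next to the carbinol carbon, which is ortho to one methoxy group and para to the other, giving (1R)-1-(2-bromo-3,5-dimethoxyphenyl)-7-[(2S,5R,7S)-7-methyl-1,6-dioxaspiro[4.4]nonan-2-yl]heptan-1-ol F4. Palladium-catalysed carbonylative lactonisation (Pd(OAc)2, Xantphos, CO, Et3N, toluene, 100 °C) then closes the phthalide and returns to the route at target 17.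

Step 4. Enantio-induction may be eroded with an unbranched, enolisable aldehyde through background addition, self-aldol or methyl transfer, and the absolute sense rests on the assumption stated above. The fallback replaces catalyst-controlled addition by reagent-controlled reduction and sets out from aldehyde 9. Lithiated methyl propiolate (LiHMDS, THF, −78 °C) should give methyl 4-hydroxy-10-[(2S,5R,7S)-7-methyl-1,6-dioxaspiro[4.4]nonan-2-yl]dec-2-ynoate F5 as C4 epimers. Dess–Martin oxidation (NaHCO3, CH2Cl2) gives the ynone methyl 4-oxo-10-[(2S,5R,7S)-7-methyl-1,6-dioxaspiro[4.4]nonan-2-yl]dec-2-ynoate F6. Midland reduction with (R)-Alpine-Borane (from (+)-α-pinene; THF, rt; ethanolamine work-up), known for alkyl 4-oxoalk-2-ynoates, should give the (4R)-alcohol and returns to the route at 11.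

Step 2. The second metalation and alkylation of the alkoxide-bearing hydrazone may be incomplete or regio-unselective, giving mono-alkylated or regioisomeric material that complicates isolation of the single spiro epimer. The fallback replaces the hydrazone linchpin by an alkyne linchpin and sets out from (S)-propylene oxide 4 and epoxide 2. Lithiated 1-(trimethylsilyl)propyne (n-BuLi, THF, −78 °C) opens 4 to give (2S)-6-(trimethylsilyl)hex-5-yn-2-ol F7, and K2CO3 in MeOH gives (2S)-hex-5-yn-2-ol F8. Its dianion (n-BuLi, 2.1 equiv) opens epoxide 2 in the presence of BF3·OEt2 (THF, −78 °C) to give (2S,8S)-tetradec-13-en-5-yne-2,8-diol F9. Gold(I)-catalysed double hydroalkoxylation (Ph3PAuCl/AgOTf, CH2Cl2, rt; 5-exo-dig and 5-endo-dig), followed by PPTS equilibration and chromatography as in the main route, returns to the route at 8. No other bis-cyclisation mode of this alkynediol gives two five-membered rings.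

Further compounds
F1 | step 7 | 1-(3,5-dimethoxyphenyl)-7-[(2S,5R,7S)-7-methyl-1,6-dioxaspiro[4.4]nonan-2-yl]heptan-1-ol (C1 epimers) | COc1cc(OC)cc(c1)C(O)CCCCCC[C@H]1CC[C@@]2(CC[C@H](C)O2)O1
F2 | step 7 | 1-(3,5-dimethoxyphenyl)-7-[(2S,5R,7S)-7-methyl-1,6-dioxaspiro[4.4]nonan-2-yl]heptan-1-one | COc1cc(OC)cc(c1)C(=O)CCCCCC[C@H]1CC[C@@]2(CC[C@H](C)O2)O1
F3 | step 7 | (1R)-1-(3,5-dimethoxyphenyl)-7-[(2S,5R,7S)-7-methyl-1,6-dioxaspiro[4.4]nonan-2-yl]heptan-1-ol | COc1cc(OC)cc(c1)[C@@H](CCCCCC[C@H]1CC[C@@]2(CC[C@H](C)O2)O1)O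
F4 | step 7 | (1R)-1-(2-bromo-3,5-dimethoxyphenyl)-7-[(2S,5R,7S)-7-methyl-1,6-dioxaspiro[4.4]nonan-2-yl]heptan-1-ol | COc1cc(OC)c(Br)c(c1)[C@@H](CCCCCC[C@H]1CC[C@@]2(CC[C@H](C)O2)O1)O
F5 | step 4 | methyl 4-hydroxy-10-[(2S,5R,7S)-7-methyl-1,6-dioxaspiro[4.4]nonan-2-yl]dec-2-ynoate (C4 epimers) | COC(=O)C#CC(O)CCCCCC[C@H]1CC[C@@]2(CC[C@H](C)O2)O1
F6 | step 4 | methyl 4-oxo-10-[(2S,5R,7S)-7-methyl-1,6-dioxaspiro[4.4]nonan-2-yl]dec-2-ynoate | COC(=O)C#CC(=O)CCCCCC[C@H]1CC[C@@]2(CC[C@H](C)O2)O1
F7 | step 2 | (2S)-6-(trimethylsilyl)hex-5-yn-2-ol | C[C@H](O)CCC#C[Si](C)(C)C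
F8 | step 2 | (2S)-hex-5-yn-2-ol | C[C@H](O)CCC#C
F9 | step 2 | (2S,8S)-tetradec-13-en-5-yne-2,8-diol | C[C@H](O)CCC#CC[C@@H](O)CCCCC=C
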